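The numbers in the tables are simulated on assumed constants, noise included.

- The product I followed was monomer in chains. Its average length is that amount divided by chains begun, so I needed a count of chains, which neither earlier run shows.

| setting | winter | summer | gamma | zeta |
|---|---|---|---|---|
| free monomer | 1 M | 1 M | 1.0 M | 1.0 M |
| transfer agent | 5 mM | 20 mM | 10.0 mM | 10.0 mM |
| initiator | 25 mM | 25 mM | 25 mM | 25 mM |
| remark | run made earlier | run made earlier |  |  |
| time |  |  | 6.0 min | 3.0 min |

| winter: time / min | winter: monomer in chains / % | summer: time / min | summer: monomer in chains / % |
|---|---|---|---|
| 0.833 | 4.5 | 0.833 | 3.9 |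
| 2.50 | 10.6 | 2.50 | 5.9 |
| 5.00 | 16.9 | 5.00 | 7.4 |
| 8.00 | 22.1 | 8.00 | 9.4 |

(standard deviation of a reading: 0.5 percentage points)

- which of the two ends with the longer chains by the average number of monomer units in a chain (chains begun, living or dead) ("neither" if they lie within 10%) (gamma / zeta / neither)
- average number of monomer units in a chain (chains begun, living or dead) at the end, gamma
- average number of monomer units in a chain (chains begun, living or dead) at the end, zeta

- the average divides the monomer in chains by the number of chains begun, living and dead together
- the earlier runs do not show the number of chains; that part of a forecast is a guess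

- From 2.50 min to 8.00 min the winter run gained 0.0209 min⁻¹ of the charge, against 0.00636 min⁻¹ in the summer run, which had more transfer agent and gained less.
- My rule of thumb was that each transfer agent stops one chain, so at the same charges of free monomer and initiator the late gain falls in a straight line with transfer agent and reaches zero where agent equals chains begun.
- Extending that line gave the chain fraction, chains begun per free monomer charged, as a reading: 0.0266. The initiator charge, at one chain each, gives a similar 0.0250.
- The line ends where transfer agent over chains begun reaches one. That ratio was 0.188 in winter and 0.753 in summer, and 0.376 for gamma and zeta, so I was interpolating.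
- Interpolating gave monomer in chains of 15.3% for gamma and 9.84% for zeta. Dividing by the chain fraction, I expected lengths of 5.77 and 3.70.
- The forecast said 11 (8 to 17) for gamma and 9 (6.5 to 15) for zeta, with gamma longer, assuming “the transfer agent is mostly consumed”. My lengths were shorter.
- The flasks gave 6.47 for gamma and 4.19 for zeta, with gamma longer.

    free monomer + initiator → living end + monomer in chains (k = 0.0240 M⁻¹ s⁻¹)
    free monomer + living end → monomer in chains + living end, rate k2*[living end]*[free monomer] (k = 0.0530 M⁻¹ s⁻¹)
    living end + transfer agent → dead chain (kL = 3.00 M⁻¹ s⁻¹)
    2 initiator → spent initiator (k = 0.0490 M⁻¹ s⁻¹)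
    free monomer → uncatalysed product (k = 0.00240 s⁻¹)

- At 6.00 min in gamma, free monomer was passing into uncatalysed product 3.3 times as fast as it was adding to living ends. By then gamma held 52.1% uncatalysed product beside 15.3% monomer in chains.
- In a neighbour of gamma, the same flask with 0.0060 M of transfer agent, 18.4% monomer in chains over my chain fraction gives 6.94; the computed length is 7.81.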